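**Strategy**

The seven-membered ring is closed last, at the bond between the ester-bearing CH carbon and the adjacent methyl carbinol carbon: this vicinal C–O pair is the retron of a ring alkene. The precursor is a cyclopentanol whose two neighbouring fully substituted ring carbons carry, on the same face, an allyl arm (methyl-bearing carbon) and a 3-methylbut-3-enyl arm (carbinol carbon). Ring-closing metathesis joins the arms, and oxidation of the spent ruthenium to RuO4 in the same flask turns the new trisubstituted alkene into the α-ketol, so one operation delivers the hydroazulene, the ring ketone and the tertiary alcohol. All cyclopentane stereocentres follow from (S)-limonene by substrate control.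

Key step: step 8

Remark: bicyclic compounds are numbered as azulenes with the isopropyl carbon as C1, the methyl-bearing ring-fusion carbon as C3a and the hydroxyl-bearing ring-fusion carbon as C8a; the face of the angular methyl group is called β, and oxidants are assumed to reach the ring alkene from the α face.

**Route**

Step 1
Reactants: 1 (S)-(−)-limonene
Product: 2 (4S)-1-methyl-4-(propan-2-yl)cyclohex-1-ene
Conditions: H2 (1 atm), RhCl(PPh3)3 (1 mol %), toluene, rt
Reagents that add atoms: none
Why: Chemoselective homogeneous hydrogenation: the rhodium catalyst should saturate the unhindered 1,1-disubstituted isopropenyl alkene far faster than the trisubstituted ring alkene, and the existing stereocentre is not touched.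

Step 2
Reactants: 2 (4S)-1-methyl-4-(propan-2-yl)cyclohex-1-ene
Product: 3 (3S)-6-oxo-3-(propan-2-yl)heptanal
Conditions: O3, CH2Cl2/MeOH, −78 °C; then Me2S, −78 °C → rt
Reagents that add atoms: ozone, [O-][O+]=O
Why: Ozonolysis with reductive work-up should cleave the only alkene to the methyl ketone and the aldehyde, the stereocentre sitting β to the aldehyde and so being configurationally safe.

Step 3
Reactants: 3 (3S)-6-oxo-3-(propan-2-yl)heptanal
Product: 4 (5R)-2-methyl-5-(propan-2-yl)cyclopent-1-ene-1-carbaldehyde
Conditions: piperidine (0.2 equiv), AcOH (0.2 equiv), toluene, reflux, azeotropic removal of water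
Reagents that add atoms: none
Why: Intramolecular aldol condensation through the aldehyde enamine, which attacks the methyl ketone (5-exo) and dehydrates to the conjugated cyclopentene carbaldehyde; the isopropyl stereocentre lies on a carbon that neither the enamine nor a dienamine can deprotonate, so it should be retained.

Step 4
Reactants: 4 (5R)-2-methyl-5-(propan-2-yl)cyclopent-1-ene-1-carbaldehyde; 5 allylmagnesium bromide
Product: 6 1-[(5R)-2-methyl-5-(propan-2-yl)cyclopent-1-en-1-yl]but-3-en-1-ol (both carbinol epimers)
Conditions: 5 (1.2 equiv), Et2O, −78 °C; aq. NH4Cl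
Reagents that add atoms: none
Why: Grignard 1,2-addition: allylmagnesium bromide should add to the aldehyde carbonyl of the hindered enal rather than in conjugate fashion; the new carbinol centre need not be controlled because step 5 erases it.

Step 5
Reactants: 6 1-[(5R)-2-methyl-5-(propan-2-yl)cyclopent-1-en-1-yl]but-3-en-1-ol
Product: 8 trimethyl{[(2R,5R)-2-methyl-5-(propan-2-yl)-2-(prop-2-en-1-yl)cyclopentylidene]methoxy}silane (E/Z mixture), via potassium aldehyde enolate 7 (not isolated)
Conditions: KH (1.5 equiv), 18-crown-6 (1.5 equiv), THF, 0 °C → rt; then TMSCl, −78 °C → rt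
Reagents that add atoms: chlorotrimethylsilane, C[Si](C)(C)Cl
Why: Anionic oxy-Cope rearrangement: the potassium alkoxide should undergo the [3,3] shift through a chair transition state that carries the allyl group to the methyl-bearing alkene carbon on the face anti to the neighbouring isopropyl group (the exocyclic arm avoids allylic strain with it), which sets the quaternary centre with methyl cis to isopropyl, and the resulting aldehyde enolate is silylated on oxygen.

Step 6
Reactants: 8 trimethyl{[(2R,5R)-2-methyl-5-(propan-2-yl)-2-(prop-2-en-1-yl)cyclopentylidene]methoxy}silane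
Product: 9 (2R,5R)-2-methyl-5-(propan-2-yl)-2-(prop-2-en-1-yl)cyclopentan-1-one
Conditions: O3 (1.0 equiv, Sudan Red 7B end point), CH2Cl2, −78 °C; then Me2S
Reagents that add atoms: ozone, [O-][O+]=O
Why: Ozonolysis: the electron-rich silyl enol ether should consume ozone much faster than the monosubstituted allyl alkene, so titration to the dye end point excises the former formyl carbon as trimethylsilyl formate and leaves the ketone, whose α stereocentre stays fixed under these neutral conditions.

Step 7
Reactants: 9 (2R,5R)-2-methyl-5-(propan-2-yl)-2-(prop-2-en-1-yl)cyclopentan-1-one; 10 4-bromo-2-methylbut-1-ene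
Product: 12 (1S,2R,5R)-2-methyl-1-(3-methylbut-3-en-1-yl)-5-(propan-2-yl)-2-(prop-2-en-1-yl)cyclopentan-1-ol, via 3-methylbut-3-enylmagnesium bromide 11 (not isolated)
Conditions: 10, Mg, THF, rt; then 9 premixed with anhydrous CeCl3 (1.5 equiv) in THF, −78 → 0 °C; aq. NH4Cl
Reagents that add atoms: none
Why: Grignard addition promoted by CeCl3, which should suppress enolisation and β-hydride reduction; the nucleophile should enter anti to the adjacent isopropyl group, that is on the face of the allyl arm, so the new tertiary hydroxyl is cis to isopropyl and to the angular methyl and the two alkene arms are cis.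

Step 8
Reactants: 12 (1S,2R,5R)-2-methyl-1-(3-methylbut-3-en-1-yl)-5-(propan-2-yl)-2-(prop-2-en-1-yl)cyclopentan-1-ol
Product: 14 (1R,3aR,6R,8aS)-6,8a-dihydroxy-3a,6-dimethyl-1-(propan-2-yl)octahydroazulen-5(1H)-one, via ring alkene 13 (not isolated)
Conditions: second-generation Grubbs catalyst RuCl2(=CHPh)(H2IMes)(PCy3) (5 mol %), CH2Cl2 (0.01 M), 40 °C; then EtOAc/MeCN/H2O (6:6:1), NaHCO3, Oxone (2KHSO5·KHSO4·K2SO4), rt
Reagents that add atoms: Oxone (potassium peroxymonosulfate), [K+].[O-]S(=O)(=O)OO
Why: Ring-closing metathesis followed in the same flask by ruthenium-catalysed ketohydroxylation: the ruthenium alkylidene should load on the monosubstituted allyl alkene, close onto the 1,1-disubstituted alkene by [2+2] cycloaddition and cycloreversion with loss of ethene to give alkene 13, after which Oxone converts the spent ruthenium into RuO4, which adds [3+2] to the new alkene and is oxidised off as the α-ketol. The closest known reaction type is the tandem olefin metathesis–oxidation sequence, here with ring-closing metathesis and ketohydroxylation. The seven-membered ring is closed by metathesis between two arms held cis on adjacent carbons of the five-membered ring, which gives the cis-fused bicycle without building strain. The new tertiary carbinol centre is set by the face of RuO4 attack, expected on the α face away from the angular methyl group, while the carbonyl must fall on the former alkene CH carbon. The step needs ring closure to win over oligomerisation, secured by high dilution and the cis arms, and it needs the oxidation to stop at the ketol, secured by the bicarbonate buffer and short contact time.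

Step 9
Reactants: 14 (1R,3aR,6R,8aS)-6,8a-dihydroxy-3a,6-dimethyl-1-(propan-2-yl)octahydroazulen-5(1H)-one
Product: 15 (1R,3aR,5R,6R,8aS)-3a,6-dimethyl-1-(propan-2-yl)decahydroazulene-5,6,8a-triol
Conditions: Me4NBH(OAc)3 (4 equiv), MeCN/AcOH (1:1), −20 °C
Reagents that add atoms: none
Why: Hydroxyl-directed triacetoxyborohydride reduction (Saksena–Evans type): the reagent should bind the tertiary α-hydroxyl and deliver hydride to the ketone from that same α face, which places the new secondary hydroxyl on the β face, trans to the tertiary one.

Step 10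
Reactants: 15 (1R,3aR,5R,6R,8aS)-3a,6-dimethyl-1-(propan-2-yl)decahydroazulene-5,6,8a-triol; 16 4-methoxybenzoyl chloride
Product: 17 (1R,3aR,5R,6R,8aS)-6,8a-dihydroxy-3a,6-dimethyl-1-(propan-2-yl)decahydroazulen-5-yl 4-methoxybenzoate (CNP0244624.1)
Conditions: 16 (1.3 equiv), Et3N, DMAP (0.1 equiv), CH2Cl2, 0 °C → rt
Reagents that add atoms: none
Why: DMAP-catalysed acylation (nucleophilic catalysis): only the secondary hydroxyl should react, because both tertiary hydroxyls are too hindered for the acylpyridinium intermediate, and no stereocentre is affected.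

**Compound list**

1 | (S)-(−)-limonene, (4S)-1-methyl-4-(prop-1-en-2-yl)cyclohex-1-ene | CC1=CC[C@@H](C(C)=C)CC1 | starting material
2 | (4S)-1-methyl-4-(propan-2-yl)cyclohex-1-ene | CC1=CC[C@@H](C(C)C)CC1 | intermediate
3 | (3S)-6-oxo-3-(propan-2-yl)heptanal | CC(=O)CC[C@H](C(C)C)CC=O | intermediate
4 | (5R)-2-methyl-5-(propan-2-yl)cyclopent-1-ene-1-carbaldehyde | O=CC1=C(C)CC[C@@H]1C(C)C | intermediate
5 | allylmagnesium bromide | C=CC[Mg]Br | starting material
6 | 1-[(5R)-2-methyl-5-(propan-2-yl)cyclopent-1-en-1-yl]but-3-en-1-ol (both carbinol epimers) | C=CCC(O)C1=C(C)CC[C@@H]1C(C)C | intermediate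
7 | potassium [(2R,5R)-2-methyl-5-(propan-2-yl)-2-(prop-2-en-1-yl)cyclopentylidene]methanolate | C=CC[C@@]1(C)CC[C@H](C(C)C)C1=C[O-].[K+] | intermediate
8 | trimethyl{[(2R,5R)-2-methyl-5-(propan-2-yl)-2-(prop-2-en-1-yl)cyclopentylidene]methoxy}silane | C=CC[C@@]1(C)CC[C@H](C(C)C)C1=CO[Si](C)(C)C | intermediate
9 | (2R,5R)-2-methyl-5-(propan-2-yl)-2-(prop-2-en-1-yl)cyclopentan-1-one | C=CC[C@@]1(C)CC[C@H](C(C)C)C1=O | intermediate
10 | 4-bromo-2-methylbut-1-ene | C=C(C)CCBr | starting material
11 | 3-methylbut-3-enylmagnesium bromide | C=C(C)CC[Mg]Br | intermediate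
12 | (1S,2R,5R)-2-methyl-1-(3-methylbut-3-en-1-yl)-5-(propan-2-yl)-2-(prop-2-en-1-yl)cyclopentan-1-ol | C=CC[C@@]1(C)CC[C@H](C(C)C)[C@@]1(O)CCC(C)=C | intermediate
13 | (1R,3aR,8aS)-3a,6-dimethyl-1-(propan-2-yl)-2,3,3a,4,7,8-hexahydroazulen-8a(1H)-ol | CC1=CC[C@@]2(C)CC[C@H](C(C)C)[C@@]2(O)CC1 | intermediate
14 | (1R,3aR,6R,8aS)-6,8a-dihydroxy-3a,6-dimethyl-1-(propan-2-yl)octahydroazulen-5(1H)-one | O=C1C[C@@]2(C)CC[C@H](C(C)C)[C@@]2(O)CC[C@@]1(C)O | intermediate
15 | (1R,3aR,5R,6R,8aS)-3a,6-dimethyl-1-(propan-2-yl)decahydroazulene-5,6,8a-triol | O[C@@H]1C[C@@]2(C)CC[C@H](C(C)C)[C@@]2(O)CC[C@@]1(C)O | intermediate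
16 | 4-methoxybenzoyl chloride | COc1ccc(C(=O)Cl)cc1 | starting material
17 | (1R,3aR,5R,6R,8aS)-6,8a-dihydroxy-3a,6-dimethyl-1-(propan-2-yl)decahydroazulen-5-yl 4-methoxybenzoate | COc1ccc(C(=O)O[C@@H]2C[C@@]3(C)CC[C@H](C(C)C)[C@@]3(O)CC[C@@]2(C)O)cc1 | target

**Step count and risks**

Total step count: 10. Longest linear sequence: 10 steps (1 → 17); compounds 5, 10 and 16 are bought.

The three steps most likely to fail:

Step 8. What may go wrong: the ruthenium oxidant approaches the ring alkene from the β face instead of the α face, so that the tertiary carbinol forms with the wrong configuration. Fallback: starting from 12, the metathesis is run alone and alkene 13 is isolated. Epoxidation with mCPBA on that same β face gives (1R,3aR,5R,6S,8aS)-5,6-epoxy-3a,6-dimethyl-1-(propan-2-yl)decahydroazulen-8a-ol F1. Acid-catalysed hydrolysis (dilute HClO4, THF/H2O), in which water opens the tertiary carbon with inversion, turns the β-face preference into the required trans-diol and returns to the route at 15.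

Step 5. What may go wrong: the alkoxide fragments by retro-allylation, or the sigmatropic shift shows poor facial control at the tetrasubstituted alkene. Fallback: starting from 4, Baeyer–Villiger oxidation (mCPBA, Na2HPO4, CH2Cl2) with migration of the alkenyl group gives (5R)-2-methyl-5-(propan-2-yl)cyclopent-1-en-1-yl formate F2. Two equivalents of MeLi (THF, 0 °C) release the regiodefined enolate, lithium (5R)-2-methyl-5-(propan-2-yl)cyclopent-1-en-1-olate F3, which is alkylated with allyl bromide anti to the isopropyl group and returns to the route at 9; steps 4 to 6 are bypassed.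

Step 6. What may go wrong: ozone also attacks the allyl alkene, so the arm needed for metathesis is lost by over-oxidation. Fallback: starting from 8, the silyl enol ether is hydrolysed (K2CO3, MeOH) to (2R,5R)-2-methyl-5-(propan-2-yl)-2-(prop-2-en-1-yl)cyclopentane-1-carbaldehyde F4 (both epimers at C1). Copper-catalysed aerobic deformylation (Cu(OAc)2, 2,2′-bipyridine, DABCO, O2, DMF, 40 °C) then cuts out the formyl carbon without touching the alkene and returns to the route at 9.

**Further compounds**

F1 | step 8 | (1R,3aR,5R,6S,8aS)-5,6-epoxy-3a,6-dimethyl-1-(propan-2-yl)decahydroazulen-8a-ol | O1[C@@H]2C[C@@]3(C)CC[C@H](C(C)C)[C@@]3(O)CC[C@]12C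
F2 | step 5 | (5R)-2-methyl-5-(propan-2-yl)cyclopent-1-en-1-yl formate | O=COC1=C(C)CC[C@@H]1C(C)C
F3 | step 5 | lithium (5R)-2-methyl-5-(propan-2-yl)cyclopent-1-en-1-olate | [Li+].[O-]C1=C(C)CC[C@@H]1C(C)C
F4 | step 6 | (2R,5R)-2-methyl-5-(propan-2-yl)-2-(prop-2-en-1-yl)cyclopentane-1-carbaldehyde | C=CC[C@@]1(C)CC[C@H](C(C)C)C1C=O
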